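**Retrosynthetic overview**
1. δ-Tocopherol ⇒ open the dihydropyran ring at O1–C8a to a 3-(3-hydroxyalkyl)-5-methylphenol; this ring is closed last by anodic para-C–H etherification, with the carbinol C–O bond untouched.
2. C4–C4a (ArCH2) ⇒ hydroboration / B-alkyl Suzuki coupling of (3R,7R,11R)-isophytol with 3-bromo-5-methylphenol (the aromatic ring is bought).
3. Isophytol C5–C6 (tocopherol C2′–C3′) ⇒ photoredox/Ni decarboxylative sp3–sp3 coupling of the ring-opened carboxylate of (R)-lavender lactone with a (2R,6R)-C14 bromide.
4. The lactone ⇐ (R)-linalool (supplies C2); the C14 bromide ⇐ natural phytol by ozonolysis, Norrish II excision of C3, ozonolysis/reduction and bromination (supplies C4′, C8′).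
5. Ring order: temporary γ-lactone (formed step 1, opened step 6), then the chroman O-ring (step 8).

Assumption: commercial natural phytol is the (7R,11R) material (its E/Z ratio is irrelevant because C2=C3 is cleaved) and commercial (−)-linalool is the R enantiomer at high ee.

**Step 1**
Reactants: 1, (R)-(−)-linalool
Product: 2, (R)-lavender lactone [(5R)-5-ethenyl-5-methyloxolan-2-one]
Conditions: O3, pyridine, CH2Cl2, −78 °C (Sudan Red 7B end-point); then TEMPO (10 mol %), PhI(OAc)2, CH2Cl2, rt (one pot)
Reagents that add atoms: ozone, [O-][O+]=O (supplies the carbonyl oxygen)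
Why: Chemoselective ozonolysis cleaves the electron-rich trisubstituted alkene much faster than the vinyl group, the γ-hydroxy aldehyde closes to the lactol, and TEMPO/PhI(OAc)2 (oxoammonium oxidation) gives the lactone; the tertiary carbinol centre bought in linalool is untouched and becomes C2.

**Step 2**
Reactants: 3, natural phytol [(2E,7R,11R)-3,7,11,15-tetramethylhexadec-2-en-1-ol]
Product: 4, (6R,10R)-6,10,14-trimethylpentadecan-2-one (phytone)
Conditions: O3, CH2Cl2/MeOH, −78 °C; Me2S, → rt
Reagents that add atoms: ozone, [O-][O+]=O
Why: Ozonolysis (Criegee) of the only alkene gives the C18 methyl ketone and glycolaldehyde; the two methyl-bearing centres (future 4′R, 8′R) are remote and untouched.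

**Step 3**
Reactants: 4, phytone
Product: 5, (3R,7R)-3,7,11-trimethyldodec-1-ene
Conditions: hν (Hg lamp, Pyrex, λ > 290 nm), degassed pentane (0.02 M), rt
Reagents that add atoms: none
Why: Norrish type II fragmentation: n→π* excitation, 1,5-H abstraction from the γ-CH2 and β-scission of the 1,4-biradical expel acetone (as its enol) and leave the terminal alkene; the adjacent CH(CH3) centre is never a radical site, so it stays R.

**Step 4**
Reactants: 5, (3R,7R)-3,7,11-trimethyldodec-1-ene
Product: 6, (2R,6R)-2,6,10-trimethylundecan-1-ol
Conditions: O3, CH2Cl2/MeOH, −78 °C; NaBH4, −78 → 0 °C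
Reagents that add atoms: ozone, [O-][O+]=O
Why: Ozonolysis with direct borohydride work-up reduces the α-methyl aldehyde at low temperature before it can enolise, so the 2R centre is preserved.

**Step 5**
Reactants: 6, (2R,6R)-2,6,10-trimethylundecan-1-ol
Product: 7, (2R,6R)-1-bromo-2,6,10-trimethylundecane
Conditions: CBr4, PPh3, CH2Cl2, 0 °C
Reagents that add atoms: carbon tetrabromide, BrC(Br)(Br)Br
Why: Appel bromination at the primary carbon; no stereocentre is involved.

**Step 6**
Reactants: 2, (R)-lavender lactone; 7, (2R,6R)-1-bromo-2,6,10-trimethylundecane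
Product: 8, (3R,7R,11R)-isophytol [(3R,7R,11R)-3,7,11,15-tetramethylhexadec-1-en-3-ol]
Conditions: 2 (2 equiv), CsOH·H2O (2 equiv), THF/H2O, rt, evaporate; then 7 (1 equiv), [Ir{dF(CF3)ppy}2(dtbbpy)]PF6 (2 mol %), NiCl2·glyme (10 mol %), 4,4′-(MeO)2bpy (10 mol %), MeCN/H2O, 450 nm LEDs, rt
Reagents that add atoms: none (the hydroxide oxygen leaves as CO2)
Why: Metallaphotoredox decarboxylative C(sp3)–C(sp3) cross-coupling: Ir(III)* oxidises the caesium γ-hydroxy carboxylate, CO2 loss gives the primary 3-hydroxyalkyl radical, and Ni joins it to the primary bromide; the basic medium keeps the hydroxy acid open, and both neighbouring stereocentres are β to the new bond and unaffected.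

**Step 7**
Reactants: 8, (3R,7R,11R)-isophytol; 9, 3-bromo-5-methylphenol
Product: 10, 3-[(3R,7R,11R)-3-hydroxy-3,7,11,15-tetramethylhexadecyl]-5-methylphenol
Conditions: 9-BBN (2.5 equiv), THF, 0 → 60 °C; then 9, Pd(OAc)2/SPhos (5/10 mol %), aq. K3PO4, THF, 65 °C
Reagents that add atoms: none (9-BBN delivers only H)
Why: Anti-Markovnikov hydroboration of the vinyl group followed by B-alkyl Suzuki–Miyaura coupling forms ArCH2–CH2 (C4a–C4); the oxygen is γ to boron so no β-elimination occurs, and the carbinol centre is untouched.

**Step 8**
Reactants: 10, the phenol–tertiary alcohol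
Product: 11, (2R,4′R,8′R)-δ-tocopherol
Conditions: graphite anode | Pt cathode, undivided cell, nBu4NPF6 (0.1 M), 2,6-lutidine (2 equiv), HFIP/CH2Cl2 (1:3), 0.01 M, 0 °C, 5 mA cm⁻², 2.5 F mol⁻¹; then aq. ascorbic acid
Reagents that add atoms: none
Why: Proposed new method: anodic dehydrogenative para-C–H etherification. Two-electron oxidation of the phenol in non-nucleophilic HFIP gives a phenoxonium ion whose only competent nucleophile is the tethered tertiary OH; six-membered closure onto the para carbon and tautomerisation give the hydroquinone mono-ether (the chroman-6-ol) without breaking the carbinol C–O bond, so C2 stays R. Over-oxidation of the more electron-rich product should stop at the reversible chromanoxylium (tocopherol phenoxonium) ion, which is returned at the cathode and by the ascorbate quench, whereas oxidation of 10 is made irreversible by ring closure. The closest known chemistry is anodic or PhI(OAc)2 oxidation of phenols with O-nucleophiles to p-quinol ethers and quinone monoketals, and dehydrogenative phenol couplings in HFIP.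

**Compound list**
1 | (R)-(−)-linalool, (3R)-3,7-dimethylocta-1,6-dien-3-ol | C=C[C@](C)(O)CCC=C(C)C | starting material
2 | (R)-lavender lactone, (5R)-5-ethenyl-5-methyloxolan-2-one | C=C[C@@]1(C)CCC(=O)O1 | intermediate
3 | natural phytol, (2E,7R,11R)-3,7,11,15-tetramethylhexadec-2-en-1-ol | OC/C=C(\C)CCC[C@H](C)CCC[C@H](C)CCCC(C)C | starting material
4 | phytone, (6R,10R)-6,10,14-trimethylpentadecan-2-one | CC(=O)CCC[C@H](C)CCC[C@H](C)CCCC(C)C | intermediate
5 | (3R,7R)-3,7,11-trimethyldodec-1-ene | C=C[C@H](C)CCC[C@H](C)CCCC(C)C | intermediate
6 | (2R,6R)-2,6,10-trimethylundecan-1-ol | OC[C@H](C)CCC[C@H](C)CCCC(C)C | intermediate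
7 | (2R,6R)-1-bromo-2,6,10-trimethylundecane | BrC[C@H](C)CCC[C@H](C)CCCC(C)C | intermediate
8 | (3R,7R,11R)-isophytol, (3R,7R,11R)-3,7,11,15-tetramethylhexadec-1-en-3-ol | C=C[C@](C)(O)CCC[C@H](C)CCC[C@H](C)CCCC(C)C | intermediate
9 | 3-bromo-5-methylphenol | Cc1cc(O)cc(Br)c1 | starting material
10 | 3-[(3R,7R,11R)-3-hydroxy-3,7,11,15-tetramethylhexadecyl]-5-methylphenol | Cc1cc(O)cc(CC[C@](C)(O)CCC[C@H](C)CCC[C@H](C)CCCC(C)C)c1 | intermediate
11 | (2R,4′R,8′R)-δ-tocopherol, (2R)-2,8-dimethyl-2-[(4R,8R)-4,8,12-trimethyltridecyl]chroman-6-ol | Cc1cc(O)cc2c1O[C@](C)(CCC[C@H](C)CCC[C@H](C)CCCC(C)C)CC2 | target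

**Totals**
Total step count: 8. Longest linear sequence: 7 (steps 2–8, from phytol). No protecting groups are used.

**Three steps most likely to fail**
- **Step 8 (proposed new step).** Risks are closure at the ortho carbon (giving the 6-methylchroman-8-ol isomer), phenol dimerisation and irreversible over-oxidation to quinone. Fallback (known chemistry): para-brominate 10 with NBS (between the two alkyl groups, as for 3,5-dimethylphenol), silylate the phenol, close the ring by Pd-catalysed intramolecular C–O coupling of the tertiary alcohol (Buchwald-type etherification), then desilylate; C2 is not involved.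
- **Step 6.** Risks are inefficient oxidation and Ni capture of an unstabilised primary radical, protodecarboxylation, and O-alkylation of the carboxylate. Fallback: drop direct carboxylate oxidation; open 2, protect the tertiary OH as its TES ether, form the N-hydroxyphthalimide ester and couple it with the alkylzinc reagent made from 7 under Ni catalysis (thermal decarboxylative Negishi), then desilylate.
- **Step 3.** Risks are a modest chemical yield (Yang cyclobutanols, some type I cleavage) and the dilute photolysis on scale. Fallback: make 6 without phytol by classical chiral-pool assembly: Cu-catalysed coupling of (R)-3,7-dimethyloctylmagnesium bromide (from (R)-citronellol) with the tosylate of the O-silyl alcohol derived from (S)-Roche ester, then desilylation.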